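| flask | substrate | reagent | remark | time |
|---|---|---|---|---|
| south | 0.034 M | 0.95 equiv | run made earlier |  |
| south-east | 0.075 M | 0.95 equiv | run made earlier |  |
| north | 0.050 M | 1.4 equiv | run made earlier |  |
| flask | 0.050 M | 0.950 equiv |  | 3.0 h |

| run | time / h | target / % | intermediate A / % |
|---|---|---|---|
| south | 0.200 | 14 | 54 |
| south | 0.500 | 18 | 57 |
| south | 1.00 | 20 | 64 |
| south | 1.50 | 20 | 69 |
| south | 2.00 | 25 | 66 |
| south | 3.00 | 19 | 68 |
| south | 4.00 | 22 | 66 |
| south-east | 0.500 | 20 | 65 |
| south-east | 1.00 | 24 | 66 |
| south-east | 1.50 | 22 | 62 |
| south-east | 2.00 | 19 | 68 |
| south-east | 2.50 | 22 | 65 |
| south-east | 3.00 | 20 | 69 |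
| south-east | 4.00 | 21 | 65 |
| north | 0.333 | 25 | 71 |
| north | 0.833 | 20 | 64 |
| north | 1.50 | 24 | 58 |
| north | 2.50 | 22 | 52 |
| north | 4.00 | 25 | 47 |

(standard deviation of a reading: 2 percentage points)

- why nothing more happens at 3.0 h, or that something still does (the reagent has run out first / it is still moving / all of the substrate has reacted)
- amount of target at 3.0 h, in percent of the substrate charged
- amount of intermediate A at 3.0 h, in percent of the substrate charged

- the reaction counts as stopped when no species that holds the substrate changes by six tenths of a point or more over the second half of the time

Whatever the clock says, I take each substrate molecule that reacts to use one reagent, so at 0.950 equiv reagent is the limiting reagent of this flask. I follow one substrate molecule to its fork: does it become target or intermediate A? In the north run target reads 25 % and later 25 %, while intermediate A falls from 71 % to 47 %, so I read the two as parallel branches and see intermediate A going on to something unseen while reagent remains.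

What are the odds at the fork? I define the target share as target over target plus intermediate A, the chance that a reacting substrate molecule becomes target. The last two readings of the south and south-east runs give 23.4 %. Those runs differ 2.21-fold in concentration yet read alike, and this flask, at the same equivalents, lies between them in concentration.

Will it be flat by 3.0 h? Both runs read flat around that time, so I expect it to be. If each reagent met fresh substrate, this flask would hold 22.2 % target. But in those same readings target and intermediate A together average 87.5 %, less than the reagent charged, so I count that target figure as a little high and take intermediate A for this flask from those readings, 67.0 %.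

The forecast says the reagent has run out first, with 21 % target, slightly below my figure, and 66 % intermediate A: “The reaction stops because the reagent runs out”.

The answer for the flask is that the reagent has run out first, with 21.5 % target and 66.7 % intermediate A; at 3.0 h, 0.028 % of the reagent charged and 8.5 % of the substrate charged remain.

    reagent + intermediate A → intermediate B (k = 0.190 M⁻¹ min⁻¹)
    intermediate B → side product (k = 0.0320 min⁻¹)
    substrate + reagent → intermediate A (k = 4.90 M⁻¹ min⁻¹)
    substrate + reagent → target (k = 1.50 M⁻¹ min⁻¹)

With the concentrations as charged in this flask, substrate has a half-life of 3.0 min by the branch to intermediate A alone, far shorter than the 1.3 h of intermediate A by its reaction with reagent alone. The target share times the substrate reacted gives 21.4 % target here. In a flask charged with 0.240 equiv of reagent, 76.1 % of the substrate remains at 3.00 h, so the same reckoning gives 5.59 % target, and that flask holds 5.61 % target.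

Readings and results were computed for substances that don't exist.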